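**Retrosynthetic overview**
- Last bond made: A‑ring C2–CH2 of the heptyl chain. The aryl bromide of a fully assembled bromo‑depside acid is coupled with heptanal used as its N–H hydrazone, so the aldehyde carbon acts as a heptyl carbanion equivalent (Ni‑catalysed, loss of N2).
- The B‑ring CO2H comes from Pinnick oxidation of a formyl group; the 2'‑OMe comes from O‑methylation of the chelated phenol after the depside ester is in place.
- The depside C–O bond comes from TFAA esterification of 2‑bromo‑4,6‑dimethoxybenzoic acid with the non‑chelated 4‑OH of 2,4‑dihydroxy‑6‑pentylbenzaldehyde.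
- The bromo acid comes from Pinnick oxidation of 2‑bromo‑4,6‑dimethoxybenzaldehyde; the B‑ring aldehyde comes from Vilsmeier formylation of olivetol.
- No ring is formed: both benzene rings are bought intact.

Assumption: the target is an achiral depside with no stereocentre, so there is no enantiomer to select and no stereocontrol step; 2‑bromo‑4,6‑dimethoxybenzaldehyde is taken as a catalogue building block (otherwise one Vilsmeier step from 1‑bromo‑3,5‑dimethoxybenzene).

**Step 1**
Reactants: 1 2-bromo-4,6-dimethoxybenzaldehyde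
Product: 2 2-bromo-4,6-dimethoxybenzoic acid
Conditions: NaClO2, NaH2PO4, 2-methyl-2-butene, t-BuOH/THF/H2O, 0 °C to rt
Reagents that add atoms: sodium chlorite, [Na+].[O-]Cl=O
Why: Pinnick (Lindgren) oxidation, in which chlorous acid adds to the aldehyde and fragments to the acid while 2-methyl-2-butene traps HOCl, so the electron-rich ring and the C–Br bond are untouched.

**Step 2**
Reactants: 3 olivetol (5-pentylbenzene-1,3-diol)
Product: 5 2,4-dihydroxy-6-pentylbenzaldehyde, via aryl iminium chloride 4 (not isolated)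
Conditions: POCl3, DMF, 0 °C to rt; then H2O, 50 °C
Reagents that add atoms: N,N-dimethylformamide, CN(C)C=O; water, O
Why: Vilsmeier–Haack formylation, in which the chloroiminium ion attacks the resorcinol carbon para to one OH and ortho to the other (the position that gives orcylaldehyde-type products from 5-alkylresorcinols) and water hydrolyses iminium 4 to the aldehyde.

**Step 3**
Reactants: 2 2-bromo-4,6-dimethoxybenzoic acid, 5 2,4-dihydroxy-6-pentylbenzaldehyde
Product: 7 4-formyl-3-hydroxy-5-pentylphenyl 2-bromo-4,6-dimethoxybenzoate, via mixed trifluoroacetic anhydride 6 (not isolated)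
Conditions: TFAA (2.5 equiv), toluene, rt, 3 h; aq. NaHCO3 work-up
Reagents that add atoms: none
Why: Trifluoroacetic anhydride-mediated esterification (mixed-anhydride/acylium activation, suited to 2,6-disubstituted benzoic acids), in which only the 4-OH of 5 is acylated because the 2-OH is hydrogen-bonded to the ortho formyl group and much less nucleophilic.

**Step 4**
Reactants: 7 4-formyl-3-hydroxy-5-pentylphenyl 2-bromo-4,6-dimethoxybenzoate
Product: 8 4-formyl-3-methoxy-5-pentylphenyl 2-bromo-4,6-dimethoxybenzoate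
Conditions: MeI (3 equiv), K2CO3 (2 equiv), dry DMF, rt
Reagents that add atoms: iodomethane, CI
Why: Williamson O-methylation of the chelated phenoxide under anhydrous conditions, where the di-ortho-substituted depside ester is too hindered to be attacked.

**Step 5**
Reactants: 8 4-formyl-3-methoxy-5-pentylphenyl 2-bromo-4,6-dimethoxybenzoate
Product: 9 4-[(2-bromo-4,6-dimethoxybenzoyl)oxy]-2-methoxy-6-pentylbenzoic acid
Conditions: NaClO2, NaH2PO4, 2-methyl-2-butene, t-BuOH/THF/H2O, 0 °C to rt
Reagents that add atoms: sodium chlorite, [Na+].[O-]Cl=O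
Why: Pinnick oxidation at about pH 4, which converts the hindered aryl aldehyde to the acid without hydrolysing the depside ester or touching the aryl bromide.

**Step 6**
Reactants: 9 4-[(2-bromo-4,6-dimethoxybenzoyl)oxy]-2-methoxy-6-pentylbenzoic acid, 10 heptanal
Product: 12 4-[(2-heptyl-4,6-dimethoxybenzoyl)oxy]-2-methoxy-6-pentylbenzoic acid, via heptanal hydrazone 11 (not isolated)
Conditions: 10 (3 equiv) added to N2H4·H2O (3 equiv), THF, rt, 1 h, 4 Å MS; then 9, Ni(cod)2 (15 mol %), PMe3 (30 mol %), DBU (3 equiv), THF, 60 °C, 16 h; 1 M HCl work-up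
Reagents that add atoms: none
Why: Nickel-catalysed denitrogenative cross-coupling of an N-unsubstituted aldehyde hydrazone with an aryl bromide (Wolff–Kishner-type carbonyl umpolung), in which Ni(0) inserts into the C–Br bond, DBU deprotonates the N-bound hydrazone 11, N2 is lost to give an aryl(heptyl)nickel species and reductive elimination forms the aryl–CH2 bond, with the acid carried as its DBU salt and the hindered aryl ester expected to resist the weakly nucleophilic hydrazone.

**Compound list**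
1 | 2-bromo-4,6-dimethoxybenzaldehyde | COc1cc(Br)c(C=O)c(OC)c1 | starting material
2 | 2-bromo-4,6-dimethoxybenzoic acid | COc1cc(Br)c(C(=O)O)c(OC)c1 | intermediate
3 | olivetol (5-pentylbenzene-1,3-diol) | CCCCCc1cc(O)cc(O)c1 | starting material
4 | N-[(2,4-dihydroxy-6-pentylphenyl)methylidene]-N-methylmethanaminium chloride (not isolated) | CCCCCc1cc(O)cc(O)c1C=[N+](C)C.[Cl-] | intermediate
5 | 2,4-dihydroxy-6-pentylbenzaldehyde | CCCCCc1cc(O)cc(O)c1C=O | intermediate
6 | 2-bromo-4,6-dimethoxybenzoic trifluoroacetic anhydride (not isolated) | COc1cc(Br)c(C(=O)OC(=O)C(F)(F)F)c(OC)c1 | intermediate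
7 | 4-formyl-3-hydroxy-5-pentylphenyl 2-bromo-4,6-dimethoxybenzoate | CCCCCc1cc(OC(=O)c2c(Br)cc(OC)cc2OC)cc(O)c1C=O | intermediate
8 | 4-formyl-3-methoxy-5-pentylphenyl 2-bromo-4,6-dimethoxybenzoate | CCCCCc1cc(OC(=O)c2c(Br)cc(OC)cc2OC)cc(OC)c1C=O | intermediate
9 | 4-[(2-bromo-4,6-dimethoxybenzoyl)oxy]-2-methoxy-6-pentylbenzoic acid | CCCCCc1cc(OC(=O)c2c(Br)cc(OC)cc2OC)cc(OC)c1C(=O)O | intermediate
10 | heptanal | CCCCCCC=O | starting material
11 | heptanal hydrazone (heptylidenehydrazine, not isolated) | CCCCCCC=NN | intermediate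
12 | 4-[(2-heptyl-4,6-dimethoxybenzoyl)oxy]-2-methoxy-6-pentylbenzoic acid | CCCCCCCc1cc(OC)cc(OC)c1C(=O)Oc1cc(CCCCC)c(C(=O)O)c(OC)c1 | target

**Totals**
Total step count: 6. Longest linear sequence: 5 steps (1 → 2 → 7 → 8 → 9 → 12, or 3 → 5 → 7 → 8 → 9 → 12).

**Steps most likely to fail**

Step 6 is the riskiest. The coupling is run on a substrate with a free carboxylic acid and an aryl ester that hydrazone or residual hydrazine could cleave, and the bromide sits ortho to the ester; hydrodebromination is a further risk. The fallback moves the same carbonyl-umpolung coupling to an early, simple substrate; it sets out from 2 and comes back to the route at 12. Acid 2 is benzylated (BnBr, K2CO3, DMF) to benzyl 2-bromo-4,6-dimethoxybenzoate F1. F1 is coupled with hydrazone 11 under the Ni(cod)2/PMe3/DBU conditions to give benzyl 2-heptyl-4,6-dimethoxybenzoate F2. Hydrogenolysis (H2, Pd/C, EtOAc) gives 2-heptyl-4,6-dimethoxybenzoic acid F3. TFAA/toluene esterification of F3 with 5 gives 4-formyl-3-hydroxy-5-pentylphenyl 2-heptyl-4,6-dimethoxybenzoate F4. MeI/K2CO3 then gives 4-formyl-3-methoxy-5-pentylphenyl 2-heptyl-4,6-dimethoxybenzoate F5, and Pinnick oxidation of F5 gives 12.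

Step 3 is second. The risk is incomplete selectivity between the 4-OH and 2-OH, or bis-acylation. The fallback differentiates the two hydroxyls before the esterification; it sets out from 5 and comes back at 8. Aldehyde 5 is benzylated at the non-chelated 4-OH (BnBr, KHCO3, MeCN, 60 °C) to 4-(benzyloxy)-2-hydroxy-6-pentylbenzaldehyde F6. Methylation (MeI, K2CO3, DMF) gives 4-(benzyloxy)-2-methoxy-6-pentylbenzaldehyde F7. Hydrogenolysis (H2 1 atm, Pd/C, EtOAc, stopped after one equivalent) gives 4-hydroxy-2-methoxy-6-pentylbenzaldehyde F8. F8 has a single free OH and is esterified with 2 (TFAA, toluene) to give 8 directly, which also bypasses step 4.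

Step 5 is third. The risk is ring chlorination of the electron-rich rings or a sluggish reaction of the 2,6-disubstituted aldehyde. The fallback carries the B-ring carboxyl at the acid oxidation level from the start, so no aldehyde is oxidised on the depside; it sets out from 3 and comes back at 12. Olivetol 3 is carboxylated (methyl magnesium carbonate, DMF, 120 °C) to 2,4-dihydroxy-6-pentylbenzoic acid F9. Benzylation of the carboxylate (BnBr, KHCO3, DMF) gives benzyl 2,4-dihydroxy-6-pentylbenzoate F10. TFAA esterification with 2 gives benzyl 4-[(2-bromo-4,6-dimethoxybenzoyl)oxy]-2-hydroxy-6-pentylbenzoate F11. MeI/K2CO3 gives benzyl 4-[(2-bromo-4,6-dimethoxybenzoyl)oxy]-2-methoxy-6-pentylbenzoate F12. Ni-catalysed coupling with hydrazone 11 gives benzyl 4-[(2-heptyl-4,6-dimethoxybenzoyl)oxy]-2-methoxy-6-pentylbenzoate F13, and hydrogenolysis (H2, Pd/C, EtOAc) gives 12.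

**Further compounds**
F1 | step 6 | benzyl 2-bromo-4,6-dimethoxybenzoate | COc1cc(Br)c(C(=O)OCc2ccccc2)c(OC)c1
F2 | step 6 | benzyl 2-heptyl-4,6-dimethoxybenzoate | CCCCCCCc1cc(OC)cc(OC)c1C(=O)OCc1ccccc1
F3 | step 6 | 2-heptyl-4,6-dimethoxybenzoic acid | CCCCCCCc1cc(OC)cc(OC)c1C(=O)O
F4 | step 6 | 4-formyl-3-hydroxy-5-pentylphenyl 2-heptyl-4,6-dimethoxybenzoate | CCCCCCCc1cc(OC)cc(OC)c1C(=O)Oc1cc(CCCCC)c(C=O)c(O)c1
F5 | step 6 | 4-formyl-3-methoxy-5-pentylphenyl 2-heptyl-4,6-dimethoxybenzoate | CCCCCCCc1cc(OC)cc(OC)c1C(=O)Oc1cc(CCCCC)c(C=O)c(OC)c1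
F6 | step 3 | 4-(benzyloxy)-2-hydroxy-6-pentylbenzaldehyde | CCCCCc1cc(OCc2ccccc2)cc(O)c1C=O
F7 | step 3 | 4-(benzyloxy)-2-methoxy-6-pentylbenzaldehyde | CCCCCc1cc(OCc2ccccc2)cc(OC)c1C=O
F8 | step 3 | 4-hydroxy-2-methoxy-6-pentylbenzaldehyde | CCCCCc1cc(O)cc(OC)c1C=O
F9 | step 5 | 2,4-dihydroxy-6-pentylbenzoic acid | CCCCCc1cc(O)cc(O)c1C(=O)O
F10 | step 5 | benzyl 2,4-dihydroxy-6-pentylbenzoate | CCCCCc1cc(O)cc(O)c1C(=O)OCc1ccccc1
F11 | step 5 | benzyl 4-[(2-bromo-4,6-dimethoxybenzoyl)oxy]-2-hydroxy-6-pentylbenzoate | CCCCCc1cc(OC(=O)c2c(Br)cc(OC)cc2OC)cc(O)c1C(=O)OCc1ccccc1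
F12 | step 5 | benzyl 4-[(2-bromo-4,6-dimethoxybenzoyl)oxy]-2-methoxy-6-pentylbenzoate | CCCCCc1cc(OC(=O)c2c(Br)cc(OC)cc2OC)cc(OC)c1C(=O)OCc1ccccc1
F13 | step 5 | benzyl 4-[(2-heptyl-4,6-dimethoxybenzoyl)oxy]-2-methoxy-6-pentylbenzoate | CCCCCCCc1cc(OC)cc(OC)c1C(=O)Oc1cc(CCCCC)c(C(=O)OCc2ccccc2)c(OC)c1
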